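The route cuts the ten-membered carbocycle (ring A, C1–C10 in germacrane numbering) at C5–C6 and exploits the allylic carbinol C4=C5–C6(O) that sits beside the lactone-fusion carbon C7. An intramolecular Nozaki–Hiyama–Kishi addition of an (E)-alkenyl iodide (C5) to a C6 aldehyde closes ring A, preserves the 4E olefin and sets the C6 stereocentre under control of C7 in one operation. The seco-precursor already holds the trans α-methylene-γ-butyrolactone (ring B), made by an anti-selective chromium allylation with a bromomethyl butenolide followed by translactonisation, and the C3–C5 iodoalkene unit, made by an asymmetric β-iodo Morita–Baylis–Hillman coupling.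

Key step: step 12

Numbering: all carbons carry their germacrane numbers throughout (C11 to C13 are the lactone carbons with C13 the exocyclic methylene, C14 is the methyl on C10, C15 the oxymethyl on C4).

Assumption: 3-(bromomethyl)furan-2(5H)-one (16) is bought as a catalogue building block, and the catalyst enantiomer named in step 3 is that expected to give Si-face attack at C3; should the sense be the opposite, the mirror-image catalyst is used. In step 9, the ligand enantiomer that gives Re-face attack at C8 is chosen by trial.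

Step 1
Reactants: 1 tert-butyl(but-3-yn-1-yloxy)dimethylsilane; 2 oxirane
Product: 5 (3E)-6-{[tert-butyl(dimethyl)silyl]oxy}-4-methylhex-3-en-1-ol, via alkenyldimethylalane 3 (not isolated), via lithium alkenylalanate 4 (not isolated)
Conditions: AlMe3, Cp2ZrCl2 (20 mol%), CH2Cl2, 0 °C to rt; n-BuLi, THF, −78 °C; then 2, −78 °C to rt; aq. Rochelle salt
Reagents that add atoms: trimethylaluminium C[Al](C)C
Why: Negishi zirconium-catalysed carboalumination adds methyl (C14) to C10 and aluminium to C1 in a syn fashion, which fixes the E-trisubstituted C1=C10 olefin, and the derived alanate opens oxirane at carbon to append C2–C3 as the homoallylic alcohol (no stereocentre is formed).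

Step 2
Reactants: 5 (3E)-6-{[tert-butyl(dimethyl)silyl]oxy}-4-methylhex-3-en-1-ol
Product: 6 (3E)-6-{[tert-butyl(dimethyl)silyl]oxy}-4-methylhex-3-enal
Conditions: Dess–Martin periodinane, NaHCO3, CH2Cl2, 0 °C; used crude
Reagents that add atoms: none
Why: Buffered Dess–Martin oxidation gives the β,γ-unsaturated aldehyde under non-basic conditions, so the C1=C10 olefin should not move into conjugation.

Step 3
Reactants: 6 (3E)-6-{[tert-butyl(dimethyl)silyl]oxy}-4-methylhex-3-enal; 7 methyl prop-2-ynoate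
Product: 10 methyl (2Z)-2-[(1R,3E)-6-{[tert-butyl(dimethyl)silyl]oxy}-1-hydroxy-4-methylhex-3-en-1-yl]-3-iodoprop-2-enoate, via silyl iodoallenolate 8 (not isolated), via trimethylsilyl ether 9 (not isolated)
Conditions: TMSI, oxazaborolidinium triflimide from (S)-o-tolyl-CBS and Tf2NH (20 mol%), CH2Cl2, −78 °C; then 10% aq. citric acid, THF, 0 °C
Reagents that add atoms: iodotrimethylsilane C[Si](C)(C)I
Why: Asymmetric three-component β-iodo Morita–Baylis–Hillman coupling, in which iodide adds to the propiolate to give a silyl allenolate that attacks the Si face of the catalyst-bound aldehyde (C3 set as R) and, under kinetic control at low temperature, gives the Z-iodoacrylate with iodine cis to the ester (the later 4E geometry).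

Step 4
Reactants: 10 methyl (2Z)-2-[(1R,3E)-6-{[tert-butyl(dimethyl)silyl]oxy}-1-hydroxy-4-methylhex-3-en-1-yl]-3-iodoprop-2-enoate
Product: 11 methyl (2Z)-2-[(1R,3E)-1,6-bis{[tert-butyl(dimethyl)silyl]oxy}-4-methylhex-3-en-1-yl]-3-iodoprop-2-enoate
Conditions: TBSOTf, 2,6-lutidine, CH2Cl2, −78 to 0 °C
Reagents that add atoms: tert-butyldimethylsilyl trifluoromethanesulfonate CC(C)(C)[Si](C)(C)OS(=O)(=O)C(F)(F)F
Why: Silylation of the hindered secondary allylic alcohol with the silyl triflate protects O3 without touching C3.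

Step 5
Reactants: 11 methyl (2Z)-2-[(1R,3E)-1,6-bis{[tert-butyl(dimethyl)silyl]oxy}-4-methylhex-3-en-1-yl]-3-iodoprop-2-enoate
Product: 12 (2E)-2-[(1R,3E)-1,6-bis{[tert-butyl(dimethyl)silyl]oxy}-4-methylhex-3-en-1-yl]-3-iodoprop-2-en-1-ol
Conditions: i-Bu2AlH (2.5 equiv), CH2Cl2, −78 °C; aq. Rochelle salt
Reagents that add atoms: none
Why: 1,2-Reduction of the enoate with DIBAL-H gives the C15 allylic alcohol and leaves the alkenyl iodide and silyl ethers intact (the olefin geometry is unchanged; only its descriptor changes).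

Step 6
Reactants: 12 (2E)-2-[(1R,3E)-1,6-bis{[tert-butyl(dimethyl)silyl]oxy}-4-methylhex-3-en-1-yl]-3-iodoprop-2-en-1-ol
Product: 13 (2E)-2-[(1R,3E)-1,6-bis{[tert-butyl(dimethyl)silyl]oxy}-4-methylhex-3-en-1-yl]-3-iodoprop-2-en-1-yl 3-methylbutanoate
Conditions: 3-methylbutanoyl chloride, pyridine, DMAP (cat.), CH2Cl2, 0 °C
Reagents that add atoms: 3-methylbutanoyl chloride CC(C)CC(Cl)=O
Why: DMAP-catalysed acylation of the primary allylic alcohol installs the C15 ester before any other hydroxyl is free.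

Step 7
Reactants: 13 (2E)-2-[(1R,3E)-1,6-bis{[tert-butyl(dimethyl)silyl]oxy}-4-methylhex-3-en-1-yl]-3-iodoprop-2-en-1-yl 3-methylbutanoate
Product: 14 (2E)-2-[(1R,3E)-1-{[tert-butyl(dimethyl)silyl]oxy}-6-hydroxy-4-methylhex-3-en-1-yl]-3-iodoprop-2-en-1-yl 3-methylbutanoate
Conditions: HF·pyridine, pyridine, THF, 0 °C
Reagents that add atoms: none
Why: Buffered fluoride desilylation should cleave the unhindered primary silyl ether at C8 much faster than the hindered secondary allylic silyl ether at C3.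

Step 8
Reactants: 14 (2E)-2-[(1R,3E)-1-{[tert-butyl(dimethyl)silyl]oxy}-6-hydroxy-4-methylhex-3-en-1-yl]-3-iodoprop-2-en-1-yl 3-methylbutanoate
Product: 15 (2E)-2-[(1R,3E)-1-{[tert-butyl(dimethyl)silyl]oxy}-4-methyl-6-oxohex-3-en-1-yl]-3-iodoprop-2-en-1-yl 3-methylbutanoate
Conditions: Dess–Martin periodinane, NaHCO3, CH2Cl2, 0 °C; used crude
Reagents that add atoms: none
Why: Buffered Dess–Martin oxidation gives the C8 aldehyde without isomerising the β,γ-olefin.

Step 9
Reactants: 15 (2E)-2-[(1R,3E)-1-{[tert-butyl(dimethyl)silyl]oxy}-4-methyl-6-oxohex-3-en-1-yl]-3-iodoprop-2-en-1-yl 3-methylbutanoate; 16 3-(bromomethyl)furan-2(5H)-one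
Product: 19 (2E)-2-[(1R,3E,6S)-1-{[tert-butyl(dimethyl)silyl]oxy}-6-hydroxy-4-methyl-6-[(3S)-4-methylidene-5-oxooxolan-3-yl]hex-3-en-1-yl]-3-iodoprop-2-en-1-yl 3-methylbutanoate, via allylchromium reagent 17 (not isolated), via trimethylsilyl ether 18 (not isolated)
Conditions: CrCl2 (10 mol%), C2-symmetric 3,6-di-tert-butyl-1,8-bis(4-isopropyl-4,5-dihydrooxazol-2-yl)carbazole (12 mol%, the enantiomer that delivers the 8S configuration), Mn powder, TMSCl, i-Pr2NEt (cat.), THF, rt; then 1 M HCl, THF, 0 °C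
Reagents that add atoms: none
Why: Chromium-catalysed asymmetric Nozaki–Hiyama allylation, in which the γ-substituent of the allylchromium reagent (the ring CH2O, C6) is locked trans to the CH2–Cr carbon so that the chair Zimmerman–Traxler transition state gives the anti C7/C8 adduct, the chiral bis(oxazolinyl)carbazole ligand on trivalent chromium selects the Re face of the aldehyde (8S, and 7S in this compound), and the alkenyl iodide is untouched because no nickel is present.

Step 10
Reactants: 19 (2E)-2-[(1R,3E,6S)-1-{[tert-butyl(dimethyl)silyl]oxy}-6-hydroxy-4-methyl-6-[(3S)-4-methylidene-5-oxooxolan-3-yl]hex-3-en-1-yl]-3-iodoprop-2-en-1-yl 3-methylbutanoate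
Product: 20 (2E)-2-[(1R,3E)-1-{[tert-butyl(dimethyl)silyl]oxy}-5-[(2S,3S)-3-(hydroxymethyl)-4-methylidene-5-oxooxolan-2-yl]-4-methylpent-3-en-1-yl]-3-iodoprop-2-en-1-yl 3-methylbutanoate
Conditions: CSA (20 mol%), CH2Cl2, rt
Reagents that add atoms: none
Why: Acid-catalysed translactonisation (5-exo-trig attack of O8 on C12) under thermodynamic control should favour the more substituted trans-4,5-disubstituted lactone on the secondary C8 oxygen and frees the primary C6 hydroxyl, so the anti adduct becomes the trans ring B without any stereocentre being touched.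

Step 11
Reactants: 20 (2E)-2-[(1R,3E)-1-{[tert-butyl(dimethyl)silyl]oxy}-5-[(2S,3S)-3-(hydroxymethyl)-4-methylidene-5-oxooxolan-2-yl]-4-methylpent-3-en-1-yl]-3-iodoprop-2-en-1-yl 3-methylbutanoate
Product: 21 (2E)-2-[(1R,3E)-1-{[tert-butyl(dimethyl)silyl]oxy}-5-[(2S,3R)-3-formyl-4-methylidene-5-oxooxolan-2-yl]-4-methylpent-3-en-1-yl]-3-iodoprop-2-en-1-yl 3-methylbutanoate
Conditions: Dess–Martin periodinane, NaHCO3, CH2Cl2, 0 °C; filtered and used at once
Reagents that add atoms: none
Why: Buffered Dess–Martin oxidation gives the C6 aldehyde under conditions mild enough that the C7 stereocentre and the exocyclic C11=C13 olefin should stay in place.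

Step 12
Reactants: 21 (2E)-2-[(1R,3E)-1-{[tert-butyl(dimethyl)silyl]oxy}-5-[(2S,3R)-3-formyl-4-methylidene-5-oxooxolan-2-yl]-4-methylpent-3-en-1-yl]-3-iodoprop-2-en-1-yl 3-methylbutanoate
Product: 24 (1(10)E,4E)-(3R,6R,7S,8S)-3-{[tert-butyl(dimethyl)silyl]oxy}-6-hydroxy-15-[(3-methylbutanoyl)oxy]germacra-1(10),4,11(13)-trien-12,8-olide, via alkenylchromium species 22 (not isolated), via chromium alkoxide 23 (not isolated)
Conditions: CrCl2 (10 equiv), NiCl2 (2 mol%), DMSO, rt, slow addition of 21 to a final 2 mM; aq. work-up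
Reagents that add atoms: none
Why: Zerovalent nickel, formed from NiCl2 and CrCl2, inserts into the C5–I bond, the alkenyl group passes to trivalent chromium with retention of the E geometry, and the alkenylchromium adds to the C6 aldehyde within the same molecule to give the chromium alkoxide. The closest known reaction type is the Nozaki–Hiyama–Kishi macrocyclisation of alkenyl iodide aldehydes to medium-ring allylic alcohols. Ring A closes in a 10-exo-trig mode by attack on the aldehyde carbon, and no other ring is formed. The new C6 stereocentre is controlled by the neighbouring C7: Felkin–Anh attack anti to the C7–C8 bond, with the sp2 carbon C11 next to the carbonyl oxygen, gives the 6,7-syn (6R) alcohol, and the trans-fused lactone together with the two E olefins limits the ring-closing conformers to those that fit this approach. The step needs chemoselective activation of the alkenyl iodide beside the enoate, the allylic ester and the silyl ether, and cyclisation in preference to oligomerisation; the nickel/chromium pair, the aldehyde selectivity of organochromium reagents, the neutral medium and high dilution should secure this.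

Step 13
Reactants: 24 (1(10)E,4E)-(3R,6R,7S,8S)-3-{[tert-butyl(dimethyl)silyl]oxy}-6-hydroxy-15-[(3-methylbutanoyl)oxy]germacra-1(10),4,11(13)-trien-12,8-olide
Product: 25 (1(10)E,4E)-(3R,6R,7R,8S)-3-{[tert-butyl(dimethyl)silyl]oxy}-6,15-bis[(3-methylbutanoyl)oxy]germacra-1(10),4,11(13)-trien-12,8-olide
Conditions: 3-methylbutanoyl chloride, pyridine, DMAP (cat.), CH2Cl2, 0 °C
Reagents that add atoms: 3-methylbutanoyl chloride CC(C)CC(Cl)=O
Why: DMAP-catalysed acylation of the secondary allylic alcohol proceeds at oxygen with retention at C6 (the C7 descriptor changes only through the priority rules).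

Step 14
Reactants: 25 (1(10)E,4E)-(3R,6R,7R,8S)-3-{[tert-butyl(dimethyl)silyl]oxy}-6,15-bis[(3-methylbutanoyl)oxy]germacra-1(10),4,11(13)-trien-12,8-olide
Product: 26 (1(10)E,4E)-(3R,6R,7R,8S)-3-hydroxy-6,15-bis[(3-methylbutanoyl)oxy]germacra-1(10),4,11(13)-trien-12,8-olide (CNP0317194.1)
Conditions: HF·pyridine, THF, 0 °C to rt
Reagents that add atoms: none
Why: Mildly acidic fluoride desilylation frees the C3 hydroxyl while avoiding base-promoted acyl migration from O15 and Michael addition to the α-methylene lactone.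

Compound list

1 | tert-butyl(but-3-yn-1-yloxy)dimethylsilane | C#CCCO[Si](C)(C)C(C)(C)C | starting material
2 | oxirane (ethylene oxide) | C1CO1 | starting material
3 | [(1E)-4-{[tert-butyl(dimethyl)silyl]oxy}-2-methylbut-1-en-1-yl]dimethylalane (formed in situ) | C[Al](C)/C=C(\C)CCO[Si](C)(C)C(C)(C)C | intermediate
4 | lithium butyl[(1E)-4-{[tert-butyl(dimethyl)silyl]oxy}-2-methylbut-1-en-1-yl]dimethylaluminate (formed in situ) | [Li+].CCCC[Al-](C)(C)/C=C(\C)CCO[Si](C)(C)C(C)(C)C | intermediate
5 | (3E)-6-{[tert-butyl(dimethyl)silyl]oxy}-4-methylhex-3-en-1-ol | CC(C)(C)[Si](C)(C)OCC/C(C)=C/CCO | intermediate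
6 | (3E)-6-{[tert-butyl(dimethyl)silyl]oxy}-4-methylhex-3-enal | CC(C)(C)[Si](C)(C)OCC/C(C)=C/CC=O | intermediate
7 | methyl prop-2-ynoate (methyl propiolate) | C#CC(=O)OC | starting material
8 | [(3-iodo-1-methoxypropa-1,2-dien-1-yl)oxy]trimethylsilane (formed in situ) | COC(O[Si](C)(C)C)=C=CI | intermediate
9 | methyl (2Z)-2-[(1R,3E)-6-{[tert-butyl(dimethyl)silyl]oxy}-4-methyl-1-[(trimethylsilyl)oxy]hex-3-en-1-yl]-3-iodoprop-2-enoate (formed in situ) | CC(C)(C)[Si](C)(C)OCC/C(C)=C/C[C@@H](O[Si](C)(C)C)/C(C(=O)OC)=C/I | intermediate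
10 | methyl (2Z)-2-[(1R,3E)-6-{[tert-butyl(dimethyl)silyl]oxy}-1-hydroxy-4-methylhex-3-en-1-yl]-3-iodoprop-2-enoate | CC(C)(C)[Si](C)(C)OCC/C(C)=C/C[C@@H](O)/C(C(=O)OC)=C/I | intermediate
11 | methyl (2Z)-2-[(1R,3E)-1,6-bis{[tert-butyl(dimethyl)silyl]oxy}-4-methylhex-3-en-1-yl]-3-iodoprop-2-enoate | CC(C)(C)[Si](C)(C)OCC/C(C)=C/C[C@@H](O[Si](C)(C)C(C)(C)C)/C(C(=O)OC)=C/I | intermediate
12 | (2E)-2-[(1R,3E)-1,6-bis{[tert-butyl(dimethyl)silyl]oxy}-4-methylhex-3-en-1-yl]-3-iodoprop-2-en-1-ol | CC(C)(C)[Si](C)(C)OCC/C(C)=C/C[C@@H](O[Si](C)(C)C(C)(C)C)/C(CO)=C/I | intermediate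
13 | (2E)-2-[(1R,3E)-1,6-bis{[tert-butyl(dimethyl)silyl]oxy}-4-methylhex-3-en-1-yl]-3-iodoprop-2-en-1-yl 3-methylbutanoate | CC(C)(C)[Si](C)(C)OCC/C(C)=C/C[C@@H](O[Si](C)(C)C(C)(C)C)/C(COC(=O)CC(C)C)=C/I | intermediate
14 | (2E)-2-[(1R,3E)-1-{[tert-butyl(dimethyl)silyl]oxy}-6-hydroxy-4-methylhex-3-en-1-yl]-3-iodoprop-2-en-1-yl 3-methylbutanoate | OCC/C(C)=C/C[C@@H](O[Si](C)(C)C(C)(C)C)/C(COC(=O)CC(C)C)=C/I | intermediate
15 | (2E)-2-[(1R,3E)-1-{[tert-butyl(dimethyl)silyl]oxy}-4-methyl-6-oxohex-3-en-1-yl]-3-iodoprop-2-en-1-yl 3-methylbutanoate | O=CC/C(C)=C/C[C@@H](O[Si](C)(C)C(C)(C)C)/C(COC(=O)CC(C)C)=C/I | intermediate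
16 | 3-(bromomethyl)furan-2(5H)-one | O=C1OCC=C1CBr | starting material
17 | dichloro[(2-oxo-2,5-dihydrofuran-3-yl)methyl]chromium, chiral ligand omitted (formed in situ) | O=C1OCC=C1C[Cr](Cl)Cl | intermediate
18 | trimethylsilyl ether of 19 at O8 (formed in situ) | C=C1C(=O)OC[C@H]1[C@@H](O[Si](C)(C)C)C/C(C)=C/C[C@@H](O[Si](C)(C)C(C)(C)C)/C(COC(=O)CC(C)C)=C/I | intermediate
19 | (2E)-2-[(1R,3E,6S)-1-{[tert-butyl(dimethyl)silyl]oxy}-6-hydroxy-4-methyl-6-[(3S)-4-methylidene-5-oxooxolan-3-yl]hex-3-en-1-yl]-3-iodoprop-2-en-1-yl 3-methylbutanoate | C=C1C(=O)OC[C@H]1[C@@H](O)C/C(C)=C/C[C@@H](O[Si](C)(C)C(C)(C)C)/C(COC(=O)CC(C)C)=C/I | intermediate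
20 | (2E)-2-[(1R,3E)-1-{[tert-butyl(dimethyl)silyl]oxy}-5-[(2S,3S)-3-(hydroxymethyl)-4-methylidene-5-oxooxolan-2-yl]-4-methylpent-3-en-1-yl]-3-iodoprop-2-en-1-yl 3-methylbutanoate | C=C1C(=O)O[C@@H](C/C(C)=C/C[C@@H](O[Si](C)(C)C(C)(C)C)/C(COC(=O)CC(C)C)=C/I)[C@@H]1CO | intermediate
21 | (2E)-2-[(1R,3E)-1-{[tert-butyl(dimethyl)silyl]oxy}-5-[(2S,3R)-3-formyl-4-methylidene-5-oxooxolan-2-yl]-4-methylpent-3-en-1-yl]-3-iodoprop-2-en-1-yl 3-methylbutanoate | C=C1C(=O)O[C@@H](C/C(C)=C/C[C@@H](O[Si](C)(C)C(C)(C)C)/C(COC(=O)CC(C)C)=C/I)[C@@H]1C=O | intermediate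
22 | alkenylchromium dichloride of 21, C5–CrCl2 in place of C5–I (formed in situ) | C=C1C(=O)O[C@@H](C/C(C)=C/C[C@@H](O[Si](C)(C)C(C)(C)C)/C(COC(=O)CC(C)C)=C/[Cr](Cl)Cl)[C@@H]1C=O | intermediate
23 | dichlorochromium alkoxide of 24 at O6 (formed in situ) | C=C1C(=O)O[C@H]2C/C(C)=C/C[C@@H](O[Si](C)(C)C(C)(C)C)/C(COC(=O)CC(C)C)=C/[C@@H](O[Cr](Cl)Cl)[C@H]12 | intermediate
24 | (1(10)E,4E)-(3R,6R,7S,8S)-3-{[tert-butyl(dimethyl)silyl]oxy}-6-hydroxy-15-[(3-methylbutanoyl)oxy]germacra-1(10),4,11(13)-trien-12,8-olide | C=C1C(=O)O[C@H]2C/C(C)=C/C[C@@H](O[Si](C)(C)C(C)(C)C)/C(COC(=O)CC(C)C)=C/[C@@H](O)[C@H]12 | intermediate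
25 | (1(10)E,4E)-(3R,6R,7R,8S)-3-{[tert-butyl(dimethyl)silyl]oxy}-6,15-bis[(3-methylbutanoyl)oxy]germacra-1(10),4,11(13)-trien-12,8-olide | C=C1C(=O)O[C@H]2C/C(C)=C/C[C@@H](O[Si](C)(C)C(C)(C)C)/C(COC(=O)CC(C)C)=C/[C@@H](OC(=O)CC(C)C)[C@H]12 | intermediate
26 | (1(10)E,4E)-(3R,6R,7R,8S)-3-hydroxy-6,15-bis[(3-methylbutanoyl)oxy]germacra-1(10),4,11(13)-trien-12,8-olide (CNP0317194.1) | C=C1C(=O)O[C@H]2C/C(C)=C/C[C@@H](O)/C(COC(=O)CC(C)C)=C/[C@@H](OC(=O)CC(C)C)[C@H]12 | target

Total step count: 14. Longest linear sequence: 14 steps (from 1 to 26).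

Steps most likely to fail

Step 12. What may go wrong is attack on the wrong face of the C6 aldehyde during ring closure, so that the 6S alcohol dominates (the macrocyclic constraint may override the Felkin–Anh preference). The fallback accepts this outcome and corrects it by inversion instead of by a better cyclisation. It sets out from 21, whose cyclisation under the same conditions then gives the 6-epimeric alcohol F1. A Mitsunobu esterification of F1 with 3-methylbutanoic acid (PPh3, DIAD, toluene, 0 °C) should invert C6 and install the C6 ester in the same operation. The route is rejoined at 25.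

Step 9. What may go wrong is insufficient face selection by the chiral chromium catalyst on the flexible aldehyde, or migration of the C1=C10 olefin of 15 into conjugation under the amine and silyl chloride. The fallback changes the allyl metal from chromium to boron and the source of asymmetry to a chiral Brønsted acid. It sets out from 16, which a Miyaura-type allylic borylation (B2pin2, Pd2(dba)3 cat., toluene, 50 °C) should convert into the pinacol allylboronate F2. Allylboration of 15 with F2 under chiral phosphoric acid catalysis ((R)-TRIP, toluene, −30 °C, enantiomer chosen for Re-face attack) passes through the same closed chair with the ring-locked γ-substituent and should give the anti borate F3. Hydrolysis of F3 on aqueous work-up gives 19, where the route is rejoined.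

Step 3. What may go wrong is low enantioselectivity in the catalytic coupling with this unbranched, β,γ-unsaturated aliphatic aldehyde. The fallback replaces asymmetric catalysis by resolution. It sets out from 6 and 7, whose uncatalysed coupling promoted by MgI2 (CH2Cl2, 0 °C) should give 10 as a racemate, that is, together with its enantiomer F4. Lipase-mediated acylation (Pseudomonas cepacia lipase, vinyl acetate, hexane) is expected, from the usual empirical preference of lipases for this arrangement of large and medium groups, to acylate the R alcohol and give the acetate F5, which is separated from unreacted F4. Hydrolysis of F5 with the same lipase in pH 7 buffer returns 10, where the route is rejoined.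

Further compounds

F1 | step 12 | (1(10)E,4E)-(3R,6S,7S,8S)-3-{[tert-butyl(dimethyl)silyl]oxy}-6-hydroxy-15-[(3-methylbutanoyl)oxy]germacra-1(10),4,11(13)-trien-12,8-olide (6-epimer of 24) | C=C1C(=O)O[C@H]2C/C(C)=C/C[C@@H](O[Si](C)(C)C(C)(C)C)/C(COC(=O)CC(C)C)=C/[C@H](O)[C@H]12
F2 | step 9 | 3-[(4,4,5,5-tetramethyl-1,3,2-dioxaborolan-2-yl)methyl]furan-2(5H)-one | O=C1OCC=C1CB1OC(C)(C)C(C)(C)O1
F3 | step 9 | pinacol borate of 19 at O8 | C=C1C(=O)OC[C@H]1[C@@H](OB1OC(C)(C)C(C)(C)O1)C/C(C)=C/C[C@@H](O[Si](C)(C)C(C)(C)C)/C(COC(=O)CC(C)C)=C/I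
F4 | step 3 | methyl (2Z)-2-[(1S,3E)-6-{[tert-butyl(dimethyl)silyl]oxy}-1-hydroxy-4-methylhex-3-en-1-yl]-3-iodoprop-2-enoate (enantiomer of 10) | CC(C)(C)[Si](C)(C)OCC/C(C)=C/C[C@H](O)/C(C(=O)OC)=C/I
F5 | step 3 | methyl (2Z)-2-[(1R,3E)-1-(acetyloxy)-6-{[tert-butyl(dimethyl)silyl]oxy}-4-methylhex-3-en-1-yl]-3-iodoprop-2-enoate | CC(C)(C)[Si](C)(C)OCC/C(C)=C/C[C@@H](OC(C)=O)/C(C(=O)OC)=C/I
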